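**Target:** 13, 6-hydroxy-7-methoxy-3-(3,4,5-trimethoxyphenyl)-4H-chromen-4-one, C19H18O7, no stereocentre.

## Structural features

The target 13 is an isoflavone. Its benzene ring A (C4a, C5 to C8, C8a) is fused through the C4a–C8a bond to the γ-pyranone ring C (O1, C2, C3, C4), and the 3,4,5-trimethoxyphenyl ring B is attached to C3 by a single bond. There is no stereocentre and no configurational double bond, so no stereocentres stand next to each other and the problem is one of constitution only. Ring A carries two adjacent oxygens, a free hydroxyl on C6 and a methoxyl on C7, between the unsubstituted C5 and C8. The fragile points are C2 of the pyranone (opened by hydroxide, amines and other hard nucleophiles), the electron-rich C6 phenol (easily oxidized once ring A is aromatic) and the aryl methyl ethers (cleaved by strong Lewis acids). The real difficulty is to end with a hydroxyl on C6 and a methyl ether on C7, two neighbouring oxygens that differ only in their relation to the C4 carbonyl: O7 is para to C4a, O6 is meta. The key step uses the fact that C5–C6–C7–C8 with its two oxygens is a 2,3-dioxygenated butadiene and that C4a–C8a is the second C=C bond of a monocyclic 3-aryl-4-pyranone. A sulfinyl group on the carbon that becomes C4a activates that bond and then leaves to restore it.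

## Logic of the disconnections

13 to 12: the O7–CH3 bond is cut. Keeping both ring A oxygens identical until the arene exists allows a symmetric diene earlier on. The gain is a precursor whose ring A has two equal hydroxyls. The demand is that the forward methylation distinguishes O7 from O6, which must come from the higher acidity of the hydroxyl para to the carbonyl-bearing C4a.

12 to 10 (through 11): two hydrogens are put back on C5 and C8 and silyl groups on O6 and O7. This turns the arene into a cyclohexa-1,4-diene, the retron of a cycloaddition followed by elimination. The demand is an oxidant that removes the doubly allylic hydrogens without touching ring B or C2=C3, and a sequence in which the freed catechol never meets that oxidant.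

10 to 6 and 8 (through 9): the C4a–C5 and C8–C8a bonds are cut, and a sulfinyl group is placed on C4a with hydrogen on C8a. The whole of ring A is removed in one operation, leaving a monocyclic pyranone that already holds ring B, ring C and every remaining carbon. The demands are reaction at the sulfinyl-bearing double bond only, a cis relation of sulfinyl group and C8a hydrogen for the syn elimination, and conditions that the silyl enol ethers survive.

8 to 7: the two O–Si bonds are cut, which leads back to a bulk diketone. The forward step needs double enolization toward the methyl groups (the only possibility) under anhydrous conditions.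

6 to 4 (through 5): both C–O bonds of the pyranone oxygen and both ring C=C bonds are cut, which removes the two CH carbons and the ring oxygen. The ring becomes an acyclic ketone flanked by two methylene groups, to which two one-carbon units and one oxygen from water are added. The demand is that both methylenes condense (one is activated by ketone and sulfinyl group, the other by ketone and aryl ring) and that ring closure spares the sulfoxide.

4 to 2 and 3: the bond between the carbonyl carbon and the sulfur-bearing CH2 is cut. This gives an arylacetic ester and a simple sulfoxide. The demand is that the sulfinyl carbanion adds to the ester faster than it removes a benzylic proton, with a second equivalent of anion to absorb the acidity of the product.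

2 to 1: the ester C–OMe bond is cut, which leads to the commercial acid. The forward step is a routine esterification.

## Other disconnections considered

Alternative 1: The cut is the C2–C3 bond; C2 comes from the methyl carbon of an ortho-methoxyl in the diazoketone A1. In the forward step Rh2(O2CCPh3)4 (divalent rhodium) would turn A1 into a carbene at the future C3, which would insert into a C–H bond of that methoxyl and close ring C as the isoflavanone A2. Dehydrogenation to A8 and hydrogenolysis of the benzyl ether would then lead to 13.
- In its favour: O6 (benzyl) and O7 (methyl) are differentiated from the start, so no selective alkylation is needed. On this point it is better than the chosen plan. C2 costs no reagent and the key step is catalytic.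
- Against it: the carbene can attack the methoxyl oxygen instead, giving a five-membered oxonium ylide and, after a 1,2-shift, a five-membered ring. That path is geometrically at least as accessible as the six-membered insertion. An aryl keto carbene can also attack the electron-rich ring B or undergo Wolff rearrangement.
- A1 is a diazo compound that needs an arene acylation with an activated form of 1 and a diazo transfer, and A2 is at the wrong oxidation level.
- Comparison: on structure the alternative is ahead because the oxygen pattern is fixed. On mechanism both key steps lack close precedent, but the side paths of the carbene lead to constitutional isomers of the ring system, whereas those of the cycloaddition do not. On step count the two are about equal (six to seven steps, each with one dehydrogenation after the key step).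

Alternative 2: The cut goes through both bonds from ring C to ring A, O1–C8a and C4–C4a. In the forward step CsF would release a 3-chloroaryne from the silyl triflate A3. The enolate oxygen of the formylacetate enol A4 would add to the aryne carbon remote from chlorine, and the aryl anion next to chlorine would attack the ester and expel methoxide to give A5. Hydrogenolysis over Pd/C with base could then remove chlorine and benzyl together.
- In its favour: it is the most convergent of the four plans. Ring C forms in one operation from two halves, and A4 is one formylation away from 2. The conditions are mild and the two ring A oxygens are differentiated from the outset, again better than the chosen plan on that point.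
- Against it: A3 is a pentasubstituted benzene. Its preparation (chlorination, differentiation of two oxygens, ortho-silylation, triflation) would take more steps than the whole chosen route.
- The ambident enolate of A4 can attack the aryne through carbon. The hydrodechlorination must stop before C2=C3 is reduced. Chlorine, silyl, triflate and benzyl are all discarded.
- Comparison: on structure the alternative is ahead (fixed oxygen pattern). On mechanism each key step depends on one selectivity, oxygen against carbon attack there and one C=C bond against the other here. On step economy the chosen route is clearly shorter because it starts from bulk chemicals.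

Alternative 3: The cut is the C4–C4a bond. In the forward step the activated carboxyl group of the aryloxyacrylic acid A7 (for example with P2O5/MeSO3H) would attack the ring carbon para to the methoxyl and close ring C, giving A8. Hydrogenolysis of the benzyl ether would give 13. A7 would be made from the phenol A6 and A4 by activation of the enol, addition–elimination and saponification.
- In its favour: every step is of an established type. The free hydroxyl is placed by the choice of A6, and the closure is directed to the less hindered position para to the methoxyl. The sequence is about five steps from 2.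
- On step count, on precedent and on the placement of the C6 hydroxyl this alternative is better than the chosen plan.
- Against it: only the Z isomer of A7 can cyclize, so the acid must allow isomerization. The strongly acidic medium may cleave the benzyl ether early, may expel A6 from the acetal-like aryloxyacrylate, and may let the acylium ion attack the electron-rich ring B of another molecule.
- Comparison: the chosen plan is weaker on precedent and needs a selective methylation. It has no strongly acidic step, no double-bond geometry to control and no regiochemical question in the ring-forming step. It builds ring A from a C4 unit, so the same pyranone 6 could serve other ring A patterns. That is the reason for carrying it forward here.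

Key step: step 5

Assumption: all sulfinyl compounds (3, 4, 5, 6, 9) are used as racemates at sulfur, because the sulfur atom leaves in step 5 and the target has no stereocentre.

Remark: 6, 8 and 10 are constitutionally sound as drawn in the compound list and need no correction. The design change is operational: 10 is not chromatographed, and dehydrogenation and desilylation are run as one step, so only two steps follow the key step. The ester 2 and the diene 8 are also offered by some suppliers; they are made here from bulk chemicals so that the route does not depend on their supply.

## Route

Step 1
Reactants: 1 3,4,5-trimethoxyphenylacetic acid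
Product: 2 methyl 3,4,5-trimethoxyphenylacetate
Conditions: MeOH, H2SO4 (cat.), reflux
Reagents that add atoms: methanol, CO
Why: Fischer esterification driven by methanol as solvent; nothing else in 1 is acid-labile under these conditions.

Step 2
Reactants: 2 methyl 3,4,5-trimethoxyphenylacetate; 3 racemic methyl p-tolyl sulfoxide
Product: 4 racemic 1-(4-methylbenzenesulfinyl)-3-(3,4,5-trimethoxyphenyl)propan-2-one
Conditions: 3 (2.1 equiv), LiN(iPr)2 (2.1 equiv), THF, −78 °C; then 2, −78 → −20 °C; aq NH4Cl
Reagents that add atoms: none
Why: Claisen-type acylation of an α-sulfinyl carbanion by an ester; the second equivalent of anion deprotonates the more acidic β-ketosulfoxide as it forms, which protects it from further addition, and addition at −78 °C should outrun removal of a benzylic proton from 2.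

Step 3
Reactants: 4 racemic 1-(4-methylbenzenesulfinyl)-3-(3,4,5-trimethoxyphenyl)propan-2-one
Product: 6 racemic 3-(4-methylbenzenesulfinyl)-5-(3,4,5-trimethoxyphenyl)-4H-pyran-4-one, via bis-enaminone 5 (not isolated)
Conditions: Me2NCH(OMe)2 (5 equiv), PhMe, 100 °C; evaporate; then AcOH–H2O (3:1), 60 °C
Reagents that add atoms: N,N-dimethylformamide dimethyl acetal, COC(OC)N(C)C; water, O
Why: Both methylene groups of 4 condense with the formamide acetal to give the bis-enaminone 5; aqueous acid hydrolyses one enamine to the hydroxymethylene ketone, whose enol oxygen adds to the other aminoenone and expels dimethylamine, which is the established enaminone route from 1,3-disubstituted acetones to 3,5-disubstituted 4-pyranones.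

Step 4
Reactants: 7 butane-2,3-dione
Product: 8 2,3-bis(trimethylsilyloxy)buta-1,3-diene
Conditions: TMSOTf (2.2 equiv), Et3N (2.6 equiv), Et2O, 0 °C → rt; distil
Reagents that add atoms: trimethylsilyl trifluoromethanesulfonate, C[Si](C)(C)OS(=O)(=O)C(F)(F)F
Why: Soft enolization and double O-silylation of a 1,2-diketone: the silyl triflate activates each carbonyl and triethylamine removes a methyl proton, so the diene is the only possible bis-enol ether.

Step 5
Reactants: 6 racemic 3-(4-methylbenzenesulfinyl)-5-(3,4,5-trimethoxyphenyl)-4H-pyran-4-one; 8 2,3-bis(trimethylsilyloxy)buta-1,3-diene
Product: 10 6,7-bis(trimethylsilyloxy)-3-(3,4,5-trimethoxyphenyl)-5,8-dihydro-4H-chromen-4-one, via cis-fused sulfinyl cycloadduct 9 (not isolated)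
Conditions: 8 (3 equiv), BHT (cat.), PhMe, sealed tube, 110 °C; evaporate
Reagents that add atoms: none
Why: Proposed new method: a normal-electron-demand [4+2] cycloaddition in which the C2=C3 bond of 6, its LUMO lowered by the ketone and the sulfinyl group on the same carbon, takes up the electron-rich diene 8 suprafacially, after which the adduct 9 loses 4-methylbenzenesulfenic acid by thermal syn (Ei) elimination through a five-membered transition state. The closest known reaction type is the Diels–Alder reaction of 2-sulfinylquinones and 3-sulfinylchromones with in situ sulfoxide pyrolysis; a monocyclic 4-pyranone has not been used in this way, and its partial aromatic stabilization is the reason for the high temperature and the excess of diene. Ring A is closed as a six-membered carbocycle by the cycloaddition itself, both new bonds (C4a–C5 and C8–C8a) forming on one face of the dienophile in a single, possibly asynchronous, event. The two transient stereocentres of 9, C4a and C8a, are set cis by this suprafacial addition to a ring double bond, which leaves the sulfinyl group and the C8a hydrogen on the same face as the elimination requires; both centres disappear in 10, so neither the racemic sulfur nor the facial selectivity matters. Site selectivity is needed between the two C=C bonds of 6 and is secured by the sulfinyl group, since the other double bond carries the aryl ring, is activated by the ketone alone and is more hindered. No regiochemical question arises because 8 is symmetric. Elimination toward C8a is preferred because it restores the vinylogous ester, and elimination toward C5 would give an isomeric diene that converges on the same arene in step 6. The surplus diene also intercepts the sulfenic acid, and 10 is taken on without chromatography because its silyl enol ethers are labile.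

Step 6
Reactants: 10 6,7-bis(trimethylsilyloxy)-3-(3,4,5-trimethoxyphenyl)-5,8-dihydro-4H-chromen-4-one
Product: 12 6,7-dihydroxy-3-(3,4,5-trimethoxyphenyl)-4H-chromen-4-one, via bis-silyl isoflavone 11 (not isolated)
Conditions: DDQ (1.0 equiv), PhMe, rt; filter; then MeOH, PPTS (cat.), rt
Reagents that add atoms: none
Why: Quinone dehydrogenation of a cyclohexa-1,4-diene: hydride is abstracted from the doubly allylic C5 or C8 and a proton is lost to give the arene 11; the aryl silyl ethers are then solvolysed by methanol under mild acid only after the spent and residual oxidant have been filtered off, so the free catechol should not be oxidized further.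

Step 7
Reactants: 12 6,7-dihydroxy-3-(3,4,5-trimethoxyphenyl)-4H-chromen-4-one
Product: 13 6-hydroxy-7-methoxy-3-(3,4,5-trimethoxyphenyl)-4H-chromen-4-one
Conditions: MeI (1.1 equiv), KHCO3 (1.1 equiv), DMF, 35 °C
Reagents that add atoms: iodomethane, CI
Why: Selective Williamson O-methylation of the more acidic phenol: the O7 phenoxide is stabilized through C4a by the C4 carbonyl (a vinylogous carboxylate) while O6 is meta to that carbon, so a weak base should ionize only O7, as in the known alkylation of 3,4-dihydroxybenzaldehyde and 6,7-dihydroxycoumarin at the oxygen para to the acceptor.

## Compound list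

1 | 3,4,5-trimethoxyphenylacetic acid | COc1cc(CC(=O)O)cc(OC)c1OC | starting material
2 | methyl 3,4,5-trimethoxyphenylacetate | COC(=O)Cc1cc(OC)c(OC)c(OC)c1 | intermediate
3 | methyl p-tolyl sulfoxide (racemic) | CS(=O)c1ccc(C)cc1 | starting material
4 | 1-(4-methylbenzenesulfinyl)-3-(3,4,5-trimethoxyphenyl)propan-2-one (racemic at sulfur) | Cc1ccc(S(=O)CC(=O)Cc2cc(OC)c(OC)c(OC)c2)cc1 | intermediate
5 | 1,5-bis(dimethylamino)-2-(4-methylbenzenesulfinyl)-4-(3,4,5-trimethoxyphenyl)penta-1,4-dien-3-one (racemic at sulfur; double-bond geometry not defined) | CN(C)C=C(C(=O)C(=CN(C)C)S(=O)c1ccc(C)cc1)c1cc(OC)c(OC)c(OC)c1 | intermediate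
6 | 3-(4-methylbenzenesulfinyl)-5-(3,4,5-trimethoxyphenyl)-4H-pyran-4-one (racemic at sulfur) | O=c1c(S(=O)c2ccc(C)cc2)cocc1-c1cc(OC)c(OC)c(OC)c1 | intermediate
7 | butane-2,3-dione | CC(=O)C(C)=O | starting material
8 | 2,3-bis(trimethylsilyloxy)buta-1,3-diene | C=C(O[Si](C)(C)C)C(=C)O[Si](C)(C)C | intermediate
9 | cis-fused 4a-(4-methylbenzenesulfinyl)-6,7-bis(trimethylsilyloxy)-3-(3,4,5-trimethoxyphenyl)-4a,5,8,8a-tetrahydro-4H-chromen-4-one (racemic; sulfinyl group and 8a-H on the same face, one enantiomer drawn; sulfur configuration not defined) | O=C1C(c2cc(OC)c(OC)c(OC)c2)=CO[C@H]2CC(O[Si](C)(C)C)=C(O[Si](C)(C)C)C[C@@]12S(=O)c1ccc(C)cc1 | intermediate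
10 | 6,7-bis(trimethylsilyloxy)-3-(3,4,5-trimethoxyphenyl)-5,8-dihydro-4H-chromen-4-one | C[Si](C)(C)OC1=C(O[Si](C)(C)C)Cc2occ(-c3cc(OC)c(OC)c(OC)c3)c(=O)c2C1 | intermediate
11 | 6,7-bis(trimethylsilyloxy)-3-(3,4,5-trimethoxyphenyl)-4H-chromen-4-one | C[Si](C)(C)Oc1cc2occ(-c3cc(OC)c(OC)c(OC)c3)c(=O)c2cc1O[Si](C)(C)C | intermediate
12 | 6,7-dihydroxy-3-(3,4,5-trimethoxyphenyl)-4H-chromen-4-one | Oc1cc2occ(-c3cc(OC)c(OC)c(OC)c3)c(=O)c2cc1O | intermediate
13 | 6-hydroxy-7-methoxy-3-(3,4,5-trimethoxyphenyl)-4H-chromen-4-one | COc1cc2occ(-c3cc(OC)c(OC)c(OC)c3)c(=O)c2cc1O | target

## Step count and risk

Total step count: 7. Longest linear sequence: 6 (steps 1, 2, 3, 5, 6, 7); step 4 is a one-step side branch.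

Least certain steps:

Step 5 (key step, proposed new method). The cycloaddition may be too slow because the pyranone is partly aromatic, so that the diene decomposes or oligomerizes first. The sulfenic acid may also strip the silyl groups before the product is secured. The fallback uses known chemistry, sets out from 1 and comes back to the route at 13. Acid 1 is heated with 2-methoxybenzene-1,4-diol in BF3·OEt2 at 80 °C. This Friedel–Crafts acylation should go at the ring position para to the methoxyl and ortho to a hydroxyl and give 1-(2,5-dihydroxy-4-methoxyphenyl)-2-(3,4,5-trimethoxyphenyl)ethan-1-one F1. Ring C is then closed on F1 with a one-carbon electrophile (DMF, BF3·OEt2, MsCl, 70 °C), the classical deoxybenzoin route to isoflavones. This gives 13 directly with the C6 hydroxyl and C7 methoxyl already in place.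

Step 7. The two hydroxyls may not be discriminated well enough, so that methylation at O6 or at both oxygens competes. The fallback sets out from 12 and comes back at 13.
- Acetylation (Ac2O, pyridine) gives 4-oxo-3-(3,4,5-trimethoxyphenyl)-4H-chromene-6,7-diyl diacetate F5.
- The acetate para to the carbonyl is the better acyl donor and is removed selectively (PhSH, imidazole, NMP, 0 °C) to give 7-hydroxy-4-oxo-3-(3,4,5-trimethoxyphenyl)-4H-chromen-6-yl acetate F6.
- Mitsunobu methylation (MeOH, PPh3, DIAD, THF) avoids a basic medium that would promote acyl migration and gives 7-methoxy-4-oxo-3-(3,4,5-trimethoxyphenyl)-4H-chromen-6-yl acetate F7.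
- Methanolysis (K2CO3 cat., MeOH) gives 13.

Step 2. Proton transfer from the benzylic position of the ester to the strongly basic sulfinyl carbanion may compete with addition, returning unreacted ester or causing self-condensation. The fallback sets out from 2 and comes back at 4.
- Ester 2 is acylated onto the much less basic dimethylsulfoxonium methylide (Me3S(O)I, KOtBu, THF, reflux) to give 1-(dimethyloxo-λ6-sulfanylidene)-3-(3,4,5-trimethoxyphenyl)propan-2-one F2.
- 4-Methylbenzenethiol (MeCN, rt to 50 °C) protonates the ylide and the thiolate displaces dimethyl sulfoxide, giving 1-[(4-methylphenyl)sulfanyl]-3-(3,4,5-trimethoxyphenyl)propan-2-one F3.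
- NaIO4 (MeOH–H2O, 0 °C) oxidizes the sulfide to the sulfoxide 4.

Step 3. The sulfinyl group may be lost or rearranged (Pummerer-type chemistry) during the hot condensation or the acidic ring closure. Condensation at the second methylene may be incomplete, so that acid hydrolysis reverses the condensation without closing the ring. The fallback carries sulfur through ring formation as the sulfide and oxidizes it afterwards. It sets out from 2 and comes back at 6.
- The sulfide F3 is reached from 2 by way of F2, as in the fallback for step 2.
- F3 is treated with Me2NCH(OMe)2 and then aqueous acetic acid as in step 3, to give 3-[(4-methylphenyl)sulfanyl]-5-(3,4,5-trimethoxyphenyl)-4H-pyran-4-one F4.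
- mCPBA (1.0 equiv, CH2Cl2, −20 °C) oxidizes F4 to the sulfoxide 6.

## Further compounds

F1 | step 5 | 1-(2,5-dihydroxy-4-methoxyphenyl)-2-(3,4,5-trimethoxyphenyl)ethan-1-one | COc1cc(O)c(C(=O)Cc2cc(OC)c(OC)c(OC)c2)cc1O
F2 | step 2 | 1-(dimethyloxo-λ6-sulfanylidene)-3-(3,4,5-trimethoxyphenyl)propan-2-one | CS(C)(=O)=CC(=O)Cc1cc(OC)c(OC)c(OC)c1
F3 | step 2 | 1-[(4-methylphenyl)sulfanyl]-3-(3,4,5-trimethoxyphenyl)propan-2-one | Cc1ccc(SCC(=O)Cc2cc(OC)c(OC)c(OC)c2)cc1
F4 | step 3 | 3-[(4-methylphenyl)sulfanyl]-5-(3,4,5-trimethoxyphenyl)-4H-pyran-4-one | O=c1c(Sc2ccc(C)cc2)cocc1-c1cc(OC)c(OC)c(OC)c1
F5 | step 7 | 4-oxo-3-(3,4,5-trimethoxyphenyl)-4H-chromene-6,7-diyl diacetate | CC(=O)Oc1cc2occ(-c3cc(OC)c(OC)c(OC)c3)c(=O)c2cc1OC(C)=O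
F6 | step 7 | 7-hydroxy-4-oxo-3-(3,4,5-trimethoxyphenyl)-4H-chromen-6-yl acetate | CC(=O)Oc1cc2c(=O)c(-c3cc(OC)c(OC)c(OC)c3)coc2cc1O
F7 | step 7 | 7-methoxy-4-oxo-3-(3,4,5-trimethoxyphenyl)-4H-chromen-6-yl acetate | CC(=O)Oc1cc2c(=O)c(-c3cc(OC)c(OC)c(OC)c3)coc2cc1OC
A1 | alternative 1 | 1-[5-(benzyloxy)-2,4-dimethoxyphenyl]-2-diazo-2-(3,4,5-trimethoxyphenyl)ethan-1-one | COc1cc(OC)c(C(=O)C(=[N+]=[N-])c2cc(OC)c(OC)c(OC)c2)cc1OCc1ccccc1
A2 | alternative 1 | racemic 6-(benzyloxy)-7-methoxy-3-(3,4,5-trimethoxyphenyl)chroman-4-one | COc1cc2OCC(c3cc(OC)c(OC)c(OC)c3)C(=O)c2cc1OCc1ccccc1
A3 | alternative 2 | 4-(benzyloxy)-3-chloro-5-methoxy-2-(trimethylsilyl)phenyl trifluoromethanesulfonate | COc1cc(OS(=O)(=O)C(F)(F)F)c([Si](C)(C)C)c(Cl)c1OCc1ccccc1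
A4 | alternative 2 | methyl (2Z)-3-hydroxy-2-(3,4,5-trimethoxyphenyl)prop-2-enoate | COC(=O)/C(=C\O)c1cc(OC)c(OC)c(OC)c1
A5 | alternative 2 | 6-(benzyloxy)-5-chloro-7-methoxy-3-(3,4,5-trimethoxyphenyl)chromen-4-one | COc1cc2occ(-c3cc(OC)c(OC)c(OC)c3)c(=O)c2c(Cl)c1OCc1ccccc1
A6 | alternative 3 | 4-(benzyloxy)-3-methoxyphenol | COc1cc(O)ccc1OCc1ccccc1
A7 | alternative 3 | (2Z)-3-[4-(benzyloxy)-3-methoxyphenoxy]-2-(3,4,5-trimethoxyphenyl)prop-2-enoic acid | COc1cc(O/C=C(\C(=O)O)c2cc(OC)c(OC)c(OC)c2)ccc1OCc1ccccc1
A8 | alternative 3 | 6-(benzyloxy)-7-methoxy-3-(3,4,5-trimethoxyphenyl)chromen-4-one | COc1cc2occ(-c3cc(OC)c(OC)c(OC)c3)c(=O)c2cc1OCc1ccccc1
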